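The teal run, warmer and more heavily charged than the ochre run, gains target faster at the outset and yet its last reading stands lower, at 43.7 % against 64.0 %, so when you repeat this, watch both the pace and the plateau.

common to all: gas 28 mM (held)
- ochre: starting material 0.070 M; temperature −25 °C; run made earlier
- teal: starting material 0.11 M; temperature −12 °C; run made earlier
- zeta: starting material 0.050 M; temperature −5 °C; time 2.0 d
- theta: starting material 0.050 M; temperature −20 °C; time 2.0 d

ochre run (percent of the starting material charged)

| time / d | target / % |
|---|---|
| 0.417 | 14.7 |
| 0.833 | 29.3 |
| 2.50 | 50.9 |
| 6.00 | 64.0 |

teal run (percent of the starting material charged)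

| time / h | target / % |
|---|---|
| 4.00 | 21.4 |
| 8.00 | 34.2 |
| 20.0 | 44.7 |
| 50.0 | 43.7 |

(scatter of a reading: 1 percentage point)

- the best flask by amount of target, in percent of the starting material charged; "all alike" if 1.5 percentage points covers them all (zeta / theta / all alike)
- amount of target at the end, in percent of the starting material charged, zeta
- amount of target at the end, in percent of the starting material charged, theta

- at the start none of partner is dissolved
- steps thought possible: starting material + partner <-> target + by-product; starting material -> decomposition product; gas <-> partner

I take the time scales in turn. Gas into partner comes first: ochre holds twice as much target at 0.833 d as at 0.417 d, so no lag shows, and I treat the partner as held from the first reading on. The turning comes next: with partner held it is pseudo-first-order, so the opening pace is a fraction of the charge per day, which I scale between the two runs by temperature: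

ochre 0.353 d⁻¹, teal 1.28 d⁻¹

theta 0.580 d⁻¹, zeta 2.58 d⁻¹

theta 1.16, zeta 5.15

The last line is the turnovers, the opening pace times the time. Teal was flat by 1.07 turnovers, so zeta, with more, should stand on its plateau. Teal's plateau, rescaled to the smaller charge, puts that at

0.770 = fraction made squared over fraction left, so 57.3 %,

and zeta should stand below that, being warmer than teal, for the same ratio times the charge reads larger in the colder ochre run. Theta's count equals 3.29 d of ochre, which lies between ochre's readings of 50.9 % and 64.0 %, and I lean to theta, since ochre's last reading stands above my figure for zeta. Decomposition comes last: teal's target readings fall by 1 percentage point from 20.0 h to 50.0 h, against a scatter of 1 point, so I leave it out.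

The forecast says theta, with zeta at 47 % (39 % to 54 %) and theta at 57 % (49 % to 65 %), the theta figure on the ground that “2 d at −20 °C equals about 3.5 d of ochre”, and its zeta stands below my figure of 57.3 % before the allowance for warmth.

Zeta ends at 54.3 % and theta at 60.1 %, so the best flask is theta.

    starting material + partner ⇌ target + by-product (K = 2.10, k = 3.00 × 10⁻⁴ M⁻¹ s⁻¹, Ea = 58.0 kJ mol⁻¹, ΔH = −21.0 kJ mol⁻¹)
    starting material → decomposition product (k = 1.50 × 10⁻⁸ s⁻¹, Ea = 104 kJ mol⁻¹)
    gas ⇌ partner, rate k3*(csat - [partner]) (kL = 5.90 × 10⁻⁴ s⁻¹)
    (constants at −20 °C)

At 1.00 d zeta already held 54.6 % of target and theta 45.9 %. Theta's reckoned 1.16 turnovers ended at 60.1 %, while zeta's reckoned 5.15 ended at 54.3 %. For a flask like theta kept at −35 °C, the count is 0.261, and that flask holds 22.1 % of target at 2.00 d.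

(The numbers in the tables are calculated for substances that don't exist; scatter was added.)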